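The route is cut at the two bonds of the quaternary carbon C13, which is bonded both to the ring B methylene C12 and to C4 of the isopropyl-bearing bridge of the bicyclo[2.2.1]heptane. Both bonds are formed in one operation: a C11 radical, generated from a neopentyl iodide on ring A, closes ring B by 6-endo addition to an exocyclic C13=C12 methylene on ring D, and the tertiary C13 radical then closes the norbornane by 5-exo addition to the prenyl group on C6, the C2 radical ending as the isopropyl group. The precursor is a ring A iodide joined through C8–C9 to an all-trans prenyl silyloxy methylenecyclopentane; C21 carries a silyl ether that steers the fragment coupling.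

Key step: step 12

Remark on locants: C1–C3 isopropyl (C2 = CH); C4 the CH that carries it; C5 bridge CH2; C6 bridgehead CH; C7 carbinol CH of ring D; C8 ring A/B fusion CH; C9 one-carbon bridge CH (bonded to C6, C8, C13); C10 quaternary carbon with methyl C20; C11, C12 ring B CH2; C13 quaternary bridgehead; C14 ring D CH2; C17 CHBr; C18, C19 ring A CH2; C21 carbinol carbon with methyl C22; ring A = C8, C10, C17, C18, C19, C21; ring B = C8, C9, C13, C12, C11, C10; ring D = C6, C7, C14, C13, C9.

Assumption: the chiral lithium amide of step 2 is taken to act on 2 in the same sense as on 4-tert-butylcyclohexanone (the (R,R)-amide giving the (S)-enol silane); were the sense opposite, the (S,S)-amine would be used, and any minor enantiomer of 7 should be removed after step 7 as a diastereomer of 12.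

Step 1
Reactants: 1 4-hydroxycyclohexan-1-one
Product: 2 4-(triethylsilyloxy)cyclohexan-1-one
Conditions: Et3SiCl, imidazole, CH2Cl2, 0 °C to rt
Reagents that add atoms: chlorotriethylsilane, CC[Si](Cl)(CC)CC
Why: Silyl ether formation at the only hydroxyl group is routine and gives an ether that can later be removed in the presence of a tert-butyldimethylsilyl ether.

Step 2
Reactants: 2 4-(triethylsilyloxy)cyclohexan-1-one
Product: 4 (S)-triethyl{[4-(trimethylsilyloxy)cyclohex-3-en-1-yl]oxy}silane, via lithium enolate 3 (not isolated)
Conditions: (R,R)-bis(1-phenylethyl)amine, n-BuLi, LiCl, Me3SiCl (internal quench), THF, −78 °C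
Reagents that add atoms: chlorotrimethylsilane, C[Si](C)(C)Cl
Why: Enantioselective deprotonation of the prochiral ketone by the C2-symmetric chiral lithium amide (desymmetrisation) with immediate silylation should give the (S)-enol silane, so that the C21 stereocentre is set by which of the two enantiotopic α-methylene groups is deprotonated.

Step 3
Reactants: 4 (S)-triethyl{[4-(trimethylsilyloxy)cyclohex-3-en-1-yl]oxy}silane
Product: 5 (S)-4-(triethylsilyloxy)cyclohex-2-en-1-one
Conditions: Pd(OAc)2, MeCN, rt
Reagents that add atoms: none
Why: Saegusa–Ito oxidation turns the enol silane regiospecifically into the enone and touches neither the C21 stereocentre nor the triethylsilyl ether.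

Step 4
Reactants: 5 (S)-4-(triethylsilyloxy)cyclohex-2-en-1-one
Product: 6 (S)-2-iodo-4-(triethylsilyloxy)cyclohex-2-en-1-one
Conditions: I2, pyridine, CH2Cl2, 0 °C to rt
Reagents that add atoms: iodine, II
Why: Pyridine-mediated α-iodination of an enone (conjugate addition of pyridine, iodination of the enolate, elimination) is a standard entry to 2-iodoenones and leaves the γ-silyloxy centre unchanged.

Step 5
Reactants: 6 (S)-2-iodo-4-(triethylsilyloxy)cyclohex-2-en-1-one
Product: 7 (S)-2-methyl-4-(triethylsilyloxy)cyclohex-2-en-1-one
Conditions: Me4Sn, PdCl2(PhCN)2 (cat), AsPh3, CuI, NMP, 80 °C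
Reagents that add atoms: tetramethyltin, C[Sn](C)(C)C
Why: Stille coupling of the 2-iodoenone installs the C20 methyl group under neutral conditions, so no base is present that could eliminate the γ-silyloxy group.

Step 6
Reactants: 8 (R)-4-(tert-butyldimethylsilyloxy)cyclopent-2-en-1-one; 9 prenylmagnesium chloride
Product: 11 tert-butyldimethyl{[(1R,2R)-2-(3-methylbut-2-enyl)-4-(trimethylsilyloxy)cyclopent-3-en-1-yl]oxy}silane, via prenylcopper 10 (not isolated)
Conditions: CuBr·SMe2, THF, −78 °C; Me3SiCl, then 8; Et3N quench
Reagents that add atoms: chlorotrimethylsilane, C[Si](C)(C)Cl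
Why: Chlorosilane-accelerated conjugate addition of the allylic copper reagent, which bonds through its primary carbon, should occur anti to the C7 silyloxy group (setting C6) and deliver the C13 enolate directly as its regiodefined trimethylsilyl enol ether.

Step 7
Reactants: 11 ring D enol silane; 7 (S)-2-methyl-4-(triethylsilyloxy)cyclohex-2-en-1-one
Product: 12 (2S,3R,4R)-4-(tert-butyldimethylsilyloxy)-2-[(1S,6S)-2-methyl-6-(triethylsilyloxy)-3-(trimethylsilyloxy)cyclohex-2-en-1-yl]-3-(3-methylbut-2-enyl)cyclopentan-1-one
Conditions: Ph3CSbCl6 (5 mol %), CH2Cl2, −78 °C; pyridine quench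
Reagents that add atoms: none
Why: In this Mukaiyama–Michael addition with silyl transfer the enol silane should react at C9 on the face anti to the neighbouring prenyl group and the enone at C8 anti to its γ-silyloxy group, so each ring controls its own new centre (C9 trans to the C6 substituent, C8 trans to the C21 oxygen) and the ring A carbonyl emerges masked as the tetrasubstituted C17 enol silane.

Step 8
Reactants: 12 Michael adduct
Product: 13 C13-methylene analogue of 12 (C13=C12H2 in place of C13=O; enol silane and all stereocentres unchanged)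
Conditions: Cp2TiMe2, toluene, 70 °C, dark
Reagents that add atoms: dimethyltitanocene, C[Ti](C)(C1C=CC=C1)C1C=CC=C1
Why: Petasis methylenation is non-basic, so the only free ketone should be converted into the exocyclic alkene without β-elimination of the C7 silyloxy group, epimerisation at C9 or loss of the enol silane.

Step 9
Reactants: 13 methylene enol silane; 14 formaldehyde
Product: 16 hydroxymethyl ketone (C17=O; quaternary C10 with CH3 cis and CH2OH trans to the ring D substituent on C8), via lithium enolate 15 (not isolated)
Conditions: MeLi, THF, 0 °C; then CH2O (gas), −78 °C; NH4Cl (aq)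
Reagents that add atoms: none
Why: Cleavage of the enol silane by methyllithium gives the regiodefined lithium enolate, whose aldol reaction with monomeric formaldehyde should take place at C10 on the face opposite the bulky C8 substituent, creating the quaternary centre with the hydroxymethyl group trans to ring D.

Step 10
Reactants: 16 hydroxymethyl ketone
Product: 17 iodomethyl ketone (C11–I in place of C11–OH)
Conditions: PPh3, I2, imidazole, toluene, 80 °C
Reagents that add atoms: iodine, II
Why: Iodination of the primary alcohol through its alkoxyphosphonium salt (Appel-type) is feasible at a neopentyl carbon on heating, and the β-iodo ketone cannot eliminate because its α-carbon is quaternary.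

Step 11
Reactants: 17 iodomethyl ketone
Product: 18 radical precursor (C17 axial alcohol, cis to C11 and trans to C20; C11–I; C21–OSiEt3; C7–OSiMe2tBu; C13=C12H2; prenyl on C6)
Conditions: LiBH(s-Bu)3, THF, −78 to −20 °C; then H2O
Reagents that add atoms: none
Why: The bulky hydride should attack the C17 ketone along the equatorial direction of the chair in which the C8, C10–CH2I and C21 substituents are equatorial and C20 is axial, giving the axial alcohol, while the neopentyl iodide is inert at this temperature.

Step 12
Reactants: 18 radical precursor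
Product: 19 tetracyclic alcohol (trans-fused rings A and B, norbornane with exo isopropyl on C4; C17 axial OH; C21–OSiEt3; C7–OSiMe2tBu)
Conditions: Bu3SnH (syringe pump), AIBN, toluene, 90 °C, 0.005 M
Reagents that add atoms: none
Why: The stannyl radical abstracts iodine from C11, the primary radical adds to the terminal carbon C12 of the 1,1-disubstituted alkene (6-endo-trig, ring B) because 5-exo attack would have to build a spiro quaternary centre at C13, and the tertiary C13 radical then adds 5-exo-trig to C4 of the prenyl alkene (ring C13–C4–C5–C6–C9, completing the norbornane) before the tertiary C2 radical takes hydrogen from the stannane. The closest known reaction type is the tin hydride cascade that joins a 6-endo closure onto a 2-substituted alkene to a 5-exo closure giving a bicyclo[2.2.1]heptane from a cyclopentyl radical. C13 is fixed because the prenyl tether on C6 can reach the planar radical only from its own face of ring D, and C4 is set by the dimethyl-substituted alkene terminus taking the exo position, away from the C14–C7 bridge. The trans ring A/B fusion is already encoded in 18, where C9 and C11 are both equatorial on ring A. The step needs 6-endo over 5-exo regioselectivity and ring closure faster than hydrogen transfer, which the substitution at C13, the fully substituted C10 and the low stannane concentration should secure.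

Step 13
Reactants: 19 tetracyclic alcohol
Product: 20 C17 equatorial bromide (C21–OSiEt3 and C7–OSiMe2tBu retained)
Conditions: CBr4, PPh3, 2,6-lutidine, toluene, 0 to 60 °C
Reagents that add atoms: carbon tetrabromide, BrC(Br)(Br)Br
Why: In this Appel reaction the axial C17 oxyphosphonium group should be displaced by bromide with inversion to the equatorial bromide, a substitution known for axial alcohols next to a quaternary carbon in trans-decalins, and no other free hydroxyl group is present.

Step 14
Reactants: 20 bromide
Product: 22 C21 ketone (C17–Br, C7–OSiMe2tBu), via C21 alcohol 21 (not isolated)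
Conditions: IBX (3 equiv), DMSO, rt
Reagents that add atoms: none
Why: IBX in DMSO cleaves triethylsilyl ethers in the presence of tert-butyldimethylsilyl ethers and, in excess, oxidises the liberated secondary alcohol in the same flask, so the ketone should be reached without a separate deprotection.

Step 15
Reactants: 22 C21 ketone
Product: 23 tertiary alcohol (C21 axial OH and equatorial CH3; C17–Br; C7–OSiMe2tBu)
Conditions: MeMgBr, CeCl3, THF, −78 to 0 °C; NH4Cl (aq)
Reagents that add atoms: methylmagnesium bromide, C[Mg]Br
Why: The organocerium reagent should add to the hindered ketone (1,2-addition) without deprotonating C8, and from the equatorial direction because the axial face is blocked by the syn-axial C20 methyl group, giving the axial tertiary alcohol.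

Step 16
Reactants: 23 silyl-protected bromo diol
Product: 24 CNP0317598.2 (target)
Conditions: Bu4NF, AcOH, THF, rt to 45 °C
Reagents that add atoms: none
Why: Fluoride-mediated desilylation frees the C7 alcohol, while the equatorial neopentyl bromide has no antiperiplanar hydrogen and should resist both elimination and substitution under buffered conditions.

Compound list
1 | 4-hydroxycyclohexan-1-one | O=C1CCC(O)CC1 | starting material
2 | 4-(triethylsilyloxy)cyclohexan-1-one | O=C1CCC(O[Si](CC)(CC)CC)CC1 | intermediate
3 | lithium (S)-4-(triethylsilyloxy)cyclohex-1-en-1-olate | [Li]OC1=CC[C@@H](O[Si](CC)(CC)CC)CC1 | intermediate (not isolated)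
4 | (S)-triethyl{[4-(trimethylsilyloxy)cyclohex-3-en-1-yl]oxy}silane | C[Si](C)(C)OC1=CC[C@@H](O[Si](CC)(CC)CC)CC1 | intermediate
5 | (S)-4-(triethylsilyloxy)cyclohex-2-en-1-one | O=C1C=C[C@@H](O[Si](CC)(CC)CC)CC1 | intermediate
6 | (S)-2-iodo-4-(triethylsilyloxy)cyclohex-2-en-1-one | O=C1C(I)=C[C@@H](O[Si](CC)(CC)CC)CC1 | intermediate
7 | (S)-2-methyl-4-(triethylsilyloxy)cyclohex-2-en-1-one | O=C1C(C)=C[C@@H](O[Si](CC)(CC)CC)CC1 | intermediate
8 | (R)-4-(tert-butyldimethylsilyloxy)cyclopent-2-en-1-one | O=C1C=C[C@H](O[Si](C)(C)C(C)(C)C)C1 | starting material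
9 | prenylmagnesium chloride | CC(C)=CC[Mg]Cl | starting material
10 | prenylcopper | CC(C)=CC[Cu] | intermediate (not isolated)
11 | tert-butyldimethyl{[(1R,2R)-2-(3-methylbut-2-enyl)-4-(trimethylsilyloxy)cyclopent-3-en-1-yl]oxy}silane | C[Si](C)(C)OC1=C[C@@H](CC=C(C)C)[C@H](O[Si](C)(C)C(C)(C)C)C1 | intermediate
12 | (2S,3R,4R)-4-(tert-butyldimethylsilyloxy)-2-[(1S,6S)-2-methyl-6-(triethylsilyloxy)-3-(trimethylsilyloxy)cyclohex-2-en-1-yl]-3-(3-methylbut-2-enyl)cyclopentan-1-one | O=C1C[C@@H](O[Si](C)(C)C(C)(C)C)[C@H](CC=C(C)C)[C@H]1[C@H]2C(C)=C(O[Si](C)(C)C)CC[C@@H]2O[Si](CC)(CC)CC | intermediate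
13 | C13-methylene analogue of 12 | C=C1C[C@@H](O[Si](C)(C)C(C)(C)C)[C@H](CC=C(C)C)[C@H]1[C@H]2C(C)=C(O[Si](C)(C)C)CC[C@@H]2O[Si](CC)(CC)CC | intermediate
14 | formaldehyde | C=O | starting material
15 | lithium enolate of 13 (C17–OLi) | C=C1C[C@@H](O[Si](C)(C)C(C)(C)C)[C@H](CC=C(C)C)[C@H]1[C@H]2C(C)=C(O[Li])CC[C@@H]2O[Si](CC)(CC)CC | intermediate (not isolated)
16 | hydroxymethyl ketone (C10: CH3 cis, CH2OH trans to ring D) | C=C1C[C@@H](O[Si](C)(C)C(C)(C)C)[C@H](CC=C(C)C)[C@H]1[C@H]2[C@](C)(CO)C(=O)CC[C@@H]2O[Si](CC)(CC)CC | intermediate
17 | iodomethyl ketone | C=C1C[C@@H](O[Si](C)(C)C(C)(C)C)[C@H](CC=C(C)C)[C@H]1[C@H]2[C@](C)(CI)C(=O)CC[C@@H]2O[Si](CC)(CC)CC | intermediate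
18 | radical precursor (C17 axial alcohol, C11 iodide) | C=C1C[C@@H](O[Si](C)(C)C(C)(C)C)[C@H](CC=C(C)C)[C@H]1[C@H]2[C@](C)(CI)[C@H](O)CC[C@@H]2O[Si](CC)(CC)CC | intermediate
19 | tetracyclic C17 alcohol with C21 triethylsilyl ether and C7 tert-butyldimethylsilyl ether | CC(C)[C@@H]1C[C@@H]2[C@H]3[C@H]4[C@](C)(CC[C@@]31C[C@H]2O[Si](C)(C)C(C)(C)C)[C@H](O)CC[C@@H]4O[Si](CC)(CC)CC | intermediate
20 | C17 equatorial bromide of 19 | CC(C)[C@@H]1C[C@@H]2[C@H]3[C@H]4[C@](C)(CC[C@@]31C[C@H]2O[Si](C)(C)C(C)(C)C)[C@@H](Br)CC[C@@H]4O[Si](CC)(CC)CC | intermediate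
21 | C21 alcohol of 20 | CC(C)[C@@H]1C[C@@H]2[C@H]3[C@H]4[C@](C)(CC[C@@]31C[C@H]2O[Si](C)(C)C(C)(C)C)[C@@H](Br)CC[C@@H]4O | intermediate (not isolated)
22 | C21 ketone | CC(C)[C@@H]1C[C@@H]2[C@H]3[C@H]4[C@](C)(CC[C@@]31C[C@H]2O[Si](C)(C)C(C)(C)C)[C@@H](Br)CCC4=O | intermediate
23 | C7 tert-butyldimethylsilyl ether of the target | CC(C)[C@@H]1C[C@@H]2[C@H]3[C@H]4[C@](C)(CC[C@@]31C[C@H]2O[Si](C)(C)C(C)(C)C)[C@@H](Br)CC[C@@]4(C)O | intermediate
24 | CNP0317598.2 | CC(C)[C@@H]1C[C@@H]2[C@H]3[C@H]4[C@](C)(CC[C@@]31C[C@H]2O)[C@@H](Br)CC[C@@]4(C)O | target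

Total step count: 16. Longest linear sequence: 15 steps (steps 1–5 and 7–16, from 1).

Steps most likely to fail

Step 12. Hydrogen transfer from the stannane to the C11 or C13 radical may outrun ring closure, a 1,5-hydrogen shift to the C11 radical may intervene, or the exo preference at C4 may be eroded. Fallback: setting out from 18, an iodine atom transfer cascade without any hydrogen donor (Bu3SnSnBu3 as photochemical initiator, hν, benzene, 80 °C) lets the radicals persist until they cyclise and should give the tertiary iodide F1. Dehydroiodination with DBU then gives the isopropenyl compound F2, and hydrogenation (H2, Pd/C, EtOAc) comes back to the route at 19.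

Step 7. Addition to the α-methylated, γ-oxygenated enone may be slow, so that protodesilylation of the enol silane or loss of facial control competes. Fallback: setting out from 11 and 5, the same trityl-catalysed Mukaiyama–Michael addition to the enone without the α-methyl group should be faster and give the trisubstituted enol silane F3. Cp2TiMe2 converts this into the methylene compound F4; MeLi generates the lithium enolate F5, which is methylated with MeI to the 2-methyl ketone F6. Silylation under equilibrating conditions (Me3SiCl, NaI, Et3N, MeCN) should favour the tetrasubstituted enol silane and so comes back to the route at 13, where the C10 configuration of F6 no longer matters.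

Step 13. Elimination toward C18 or a 1,2-shift from the quaternary C10 may compete with substitution at the hindered C17, and the triethylsilyl ether may be attacked by the phosphonium bromide. Fallback: setting out from 19, the axial alcohol is converted into the triflate F7 (Tf2O, pyridine, CH2Cl2, −40 °C), which is displaced by bromide with inversion (Bu4NBr, toluene, rt) and comes back to the route at 20.

Further compounds
F1 | step 12 | tetracyclic tertiary iodide (2-iodopropan-2-yl on C4) | CC(C)(I)[C@@H]1C[C@@H]2[C@H]3[C@H]4[C@](C)(CC[C@@]31C[C@H]2O[Si](C)(C)C(C)(C)C)[C@H](O)CC[C@@H]4O[Si](CC)(CC)CC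
F2 | step 12 | tetracyclic isopropenyl compound | C=C(C)[C@@H]1C[C@@H]2[C@H]3[C@H]4[C@](C)(CC[C@@]31C[C@H]2O[Si](C)(C)C(C)(C)C)[C@H](O)CC[C@@H]4O[Si](CC)(CC)CC
F3 | step 7 | Michael adduct without C20 methyl (C10=C17 enol silane, C13 ketone) | O=C1C[C@@H](O[Si](C)(C)C(C)(C)C)[C@H](CC=C(C)C)[C@H]1[C@H]2C=C(O[Si](C)(C)C)CC[C@@H]2O[Si](CC)(CC)CC
F4 | step 7 | C13-methylene analogue of F3 | C=C1C[C@@H](O[Si](C)(C)C(C)(C)C)[C@H](CC=C(C)C)[C@H]1[C@H]2C=C(O[Si](C)(C)C)CC[C@@H]2O[Si](CC)(CC)CC
F5 | step 7 | lithium enolate of F4 | C=C1C[C@@H](O[Si](C)(C)C(C)(C)C)[C@H](CC=C(C)C)[C@H]1[C@H]2C=C(O[Li])CC[C@@H]2O[Si](CC)(CC)CC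
F6 | step 7 | 2-methyl ketone (C20 methyl trans to ring D) | C=C1C[C@@H](O[Si](C)(C)C(C)(C)C)[C@H](CC=C(C)C)[C@H]1[C@H]2[C@H](C)C(=O)CC[C@@H]2O[Si](CC)(CC)CC
F7 | step 13 | C17 axial triflate of 19 | CC(C)[C@@H]1C[C@@H]2[C@H]3[C@H]4[C@](C)(CC[C@@]31C[C@H]2O[Si](C)(C)C(C)(C)C)[C@H](OS(=O)(=O)C(F)(F)F)CC[C@@H]4O[Si](CC)(CC)CC
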